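## Structural features

The target is a monocyclic tetrahydrofuran lignan (ring O1–C2–C3–C4–C5). C2 carries a 3,4,5-trimethoxyphenyl group, C3 a hydroxymethyl group and C4 a 3,4,5-trimethoxybenzoyl group, and C5 is an unsubstituted CH2 next to the ring oxygen. C2, C3 and C4 are three contiguous stereocentres (2R,3R,4S in this numbering): aryl and hydroxymethyl are cis, hydroxymethyl and aroyl are trans. The fragile points are the C4–H alpha to the aryl ketone (epimerisable), the O1–C5 bond beta to that ketone (elimination from the enolate), and the benzylic C2–O1 bond (hydrogenolysis, acid ionisation). The gamma-hydroxy ketone could close to a hemiketal only if C3 and C4 were cis. C4 is not the real problem, because its trans arrangement is the thermodynamic one. The difficulty lies in the crowded 2,3-cis relationship and in fixing the absolute configuration from C2 alone, with the ketone brought in at the right oxidation level. The key step uses the fact that C3–C4–C5, attached to the carbinol carbon C2, is the carbon pattern of a 2,3-allenol with C4 as the central allene carbon and C5 as its CH2 terminus. The aroyl group on C4 is then an aryl iodide plus carbon monoxide, and the C3=C4 double bond left by the cyclisation is reduced under the control of C2.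

## Logic of the disconnections

12 to 11: the hydroxyl O–H is traced back to an O–Si bond. The primary oxygen must stay masked because in 6 it would be a second allenol hydroxyl able to close a ring of its own, and in the 3,4-cis series it could add to the ketone. Nothing is gained in skeleton; the demand is a final unmasking that is not basic, so that C4 and the beta-alkoxy ketone are left alone.

11 to 10: no skeletal bond is cut; only the C4–H bond is re-set. Since 3,4-trans is the stable arrangement and C4 is the only enolisable centre, the precursor may carry either C4 configuration. The forward step needs a base mild enough not to expel O1 from C5.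

10 to 9: the C3–H and C4–H bonds are removed to leave the C3=C4 double bond. This erases two stereocentres and leaves C2 as the only one. The forward step must add hydrogen to the face opposite the C2 aryl group without cleaving C2–O1, shifting the double bond or reducing the ketone.

9 to 6, 7 and 8: three bonds are cut, O1–C5, C4–C(carbonyl) and C(carbonyl)–C(aryl). The ring and the ketone disappear together, and 7 and 8 are commercial. The forward step must put the acyl group on the central allene carbon and the oxygen on the CH2 terminus (not on C3), carbonylate before any direct arylation, and leave the acidic C2–H of 9 untouched.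

6 to 3 and 4 (through 5): the C2–C3 bond is cut, the bond an SE2' addition of a propargyl metal to an aldehyde makes. Both halves are simple and the only stereocentre of 6 is set by a chiral chromium catalyst. The demands are bond formation at the substituted alkyne carbon (allenyl, not homopropargyl, carbinol), face selectivity at 4, and survival of the silyl ether next to the carbon–metal bond.

3 to 2 to 1: the C–Br bond and the O–Si bond are cut, which leads to a symmetric commercial diol. The only demand is monofunctionalisation, and a silyl group that outlasts steps 3 to 6.

## Other disconnections considered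

Alternative 1: The cut is C2–C3, made inside a lactone that links C3 (its alpha carbon, the future CH2OH carbon being the lactone carbonyl) to C4 through the future ketone carbon. Rh2(OAc)4 would decompose the trans-configured alpha-diazo-gamma-lactone A2, and the carbenoid at C3 would insert into a benzylic C–H of the trimethoxybenzyl ether to give the cis-fused endo,exo-furofuranone A1.
- In favour: 1,5 C–H insertion of a rhodium carbenoid next to an ether oxygen is an established ring closure and the cis fusion is enforced. One step would create C2 and C3 with the cis aryl/C3 relationship that is hardest to obtain. In precedent and in stereocentres made by the key step this plan is better than the chosen one, which needs a new method and creates none.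
- Against: A2 must first be made as a single enantiomer with two trans centres, one of which is destroyed when it becomes the ketone. Endo insertion must beat exo insertion and attack on the electron-rich ring. Afterwards the lactone must be reduced, the benzylic carbinol oxidised beside a primary alcohol, and C4 epimerised.
- Comparison: both plans end with the same base epimerisation at C4 and are equal there. The alternative carries the second aryl at the wrong oxidation level and would need an estimated three or more extra steps for diazo transfer and redox corrections. The chosen plan introduces the aroyl group as a ketone in a convergent three-component step.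

Alternative 2: The cut is C3–C4, with C4 carrying a second, removable aroyl group. Ph3PAuCl with AgOTf would activate the terminal alkyne of the propargylic ether A4, and the enol of its 1,3-diketone would add to the internal alkyne carbon in a 5-exo-dig Conia-ene closure to the 3-methylene-4,4-diaroyl tetrahydrofuran A3.
- In favour: gold-catalysed Conia-ene cyclisation of 1,3-dicarbonyl compounds is a known, mild reaction class. C2 would come from a propargylic carbinol, for which asymmetric alkynylation or ynone reduction is dependable. On the origin of C2 the alternative is better than the chosen plan, whose asymmetric allenylation is less secure.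
- Against: A4 joins a secondary benzylic propargylic alcohol to a diaroylmethane through an O–CH2–C link that is hard to forge and, as a beta-alkoxy diketone, easily loses the alcohol again. Cationic gold could ionise the electron-rich benzylic propargylic ether. A whole trimethoxybenzoyl unit is built in only to be removed by retro-Claisen cleavage. Hydroboration of the exocyclic alkene would have to spare the aryl ketones.
- Comparison: C3 would be set by hydroboration anti to the C2 aryl, the same facial argument as the hydrogenation of 9, so the plans are equal on that point. The alternative would need as many or more steps, uses one aryl building block twice and discards one copy, and has its weakest steps late in the route.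

Alternative 3: Two bonds are cut, O1–C2 and C4–C5, which removes O1 and C5 as formaldehyde A7 and leaves the trans-2-aryl-3-(silyloxymethyl)cyclopropane-1,1-diester A6. Sn(OTf)2 would activate the diester; the oxygen of A7 would attack the aryl-bearing carbon with inversion as the cyclopropane bond breaks, and the malonate would close on the formaldehyde carbon to give A5.
- In favour: Lewis-acid annulation of donor–acceptor cyclopropanes with aldehydes is known and stereospecific. The 2,3-cis relationship would follow directly from the trans cyclopropane with no face-selective reduction; on this point the alternative is better than the chosen plan. The silyl ether is the same as in 9 to 11, so the plans are equal in protecting-group demand.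
- Against: an enantiopure trisubstituted cyclopropane from a 1,2-disubstituted electron-rich alkene and a malonate carbenoid is hard to obtain. Partial opening to a benzylic cation would erode C2. Monomeric A7 is awkward to handle. The geminal diester has the wrong oxidation level and substitution: it needs Krapcho dealkoxycarbonylation and conversion of the remaining ester, via an N-methoxy-N-methylamide and an arylmetal, into the ketone.
- Comparison: the key step itself is closer to known chemistry than the chosen one. The sequence after it is estimated to be at least two steps longer, and the second aryl arrives late through organometallic addition rather than in the ring-forming step.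

Key step: step 4

In step 3, whichever antipode of the bis(oxazolinyl)carbazole ligand gives the (S) carbinol 6 is the one used.

## Route

Step 1
Reactants: 1 but-2-yne-1,4-diol
Product: 2 4-(triisopropylsilyloxy)but-2-yn-1-ol
Conditions: TIPSCl (1.0 equiv), imidazole (1.2 equiv), 1 (3 equiv), DMF, 0 °C to rt
Reagents that add atoms: chlorotriisopropylsilane (TIPSCl), CC(C)[Si](Cl)(C(C)C)C(C)C
Why: Statistical monosilylation of a symmetric diol used in excess (the surplus diol washes out with water); TIPS is chosen because it survives the later TMS removal, carbonate and DBU, and as a bulky, weakly donating ether it is the one least likely to be expelled from the propargyl/allenyl metal in step 3.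

Step 2
Reactants: 2 4-(triisopropylsilyloxy)but-2-yn-1-ol
Product: 3 (4-bromobut-2-ynyloxy)triisopropylsilane
Conditions: CBr4, PPh3, CH2Cl2, 0 °C
Reagents that add atoms: carbon tetrabromide, BrC(Br)(Br)Br
Why: Appel bromination; bromide displaces the alkoxyphosphonium ion of the primary propargylic alcohol under neutral conditions that leave the silyl ether intact.

Step 3
Reactants: 3 (4-bromobut-2-ynyloxy)triisopropylsilane; 4 3,4,5-trimethoxybenzaldehyde
Product: 6 (1S)-1-(3,4,5-trimethoxyphenyl)-2-(triisopropylsilyloxymethyl)buta-2,3-dien-1-ol, via trimethylsilyl ether 5 (not isolated)
Conditions: CrCl2 (10 mol %), 3,6-di-tert-butyl-1,8-bis(4-isopropyl-4,5-dihydrooxazol-2-yl)carbazole (10 mol %, the enantiomer that delivers the (1S) product), Mn (2 equiv), iPr2NEt (0.3 equiv), TMSCl (1.5 equiv), THF, rt; then K2CO3 (0.2 equiv), MeOH, 0 °C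
Reagents that add atoms: chlorotrimethylsilane, C[Si](C)(C)Cl (its silyl group is carried only by intermediate 5 and is removed again in the same step; no reagent atom remains in 6)
Why: Catalytic asymmetric Nozaki–Hiyama–Kishi-type allenylation (chromium only): Mn regenerates the low-valent chromium catalyst, which turns 3 into a propargyl/allenyl species of trivalent chromium that adds to 4 through a cyclic SE2' transition state at the substituted alkyne carbon, giving the allenyl and not the homopropargyl carbinol, while TMSCl frees the catalyst as silyl ether 5, which mild methanolysis cleaves without touching the TIPS ether; the tridentate ligand on chromium selects the aldehyde face and sets the carbinol centre (S in 5 and 6; it becomes C2 of 12).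

Step 4
Reactants: 6 (1S)-1-(3,4,5-trimethoxyphenyl)-2-(triisopropylsilyloxymethyl)buta-2,3-dien-1-ol; 7 5-iodo-1,2,3-trimethoxybenzene; 8 carbon monoxide
Product: 9 [(5S)-5-(3,4,5-trimethoxyphenyl)-4-(triisopropylsilyloxymethyl)-2,5-dihydrofuran-3-yl](3,4,5-trimethoxyphenyl)methanone (in the ring numbering used here: (2S)-2-aryl-4-aroyl-3-silyloxymethyl-2,5-dihydrofuran)
Conditions: Pd(PPh3)4 (5 mol %), CO (1 atm), K2CO3 (2 equiv), MeCN, 50 °C
Reagents that add atoms: none
Why: Proposed new method: oxidative addition of zerovalent palladium to the C–I bond of 7 and migratory insertion of 8 should give an aroylpalladium iodide (divalent palladium) that engages the C4=C5 bond of 6 either as a soft electrophile, triggering anti attack of the C2 hydroxyl on C5 and leaving a C4 vinylpalladium aroyl species that reductively eliminates the C4–acyl bond, or by acyl transfer to the central carbon to give a 2-aroyl-pi-allyl complex whose unsubstituted CH2 terminus is taken by the oxygen; both channels converge on 9 and return zerovalent palladium. The closest known reaction types are the palladium-catalysed coupling–cyclisation of 2,3-allenols with aryl halides, the carbonylative aroylation–cyclisation of 2-alkynylphenols to 3-aroylbenzofurans, and the capture by heteronucleophiles of 2-acyl-pi-allyl complexes made from aryl iodides, carbon monoxide and allenes; the new element is the union of carbonylation with this closure of an allenol. The one ring is closed by O1–C5 bond formation, 5-endo-trig on the coordinated allene or attack at the distal terminus of the pi-allyl unit held in its anti geometry. No stereocentre is created: C2 comes unchanged from 6, and because C5 is an unsubstituted CH2 there is no allene axis to match. The step needs acyl on the central carbon, oxygen on C5 and not on C3, and carbonylation ahead of direct arylation or O-aroylation: the central allene carbon is the inherent site of both vinylpalladium formation and acyl transfer, C3 is fully substituted while C5 is unhindered, a kinetically formed 2-(1-aroylvinyl)oxirane would be an activated allylic electrophile that zerovalent palladium can re-ionise towards the strain-free conjugated enone, and a CO atmosphere with an electron-rich aryl group favours fast acyl formation. Solid K2CO3 in MeCN is a weak, sparingly soluble acceptor for HI, chosen so that the vinylogous, benzylic C2–H of 9 is not removed.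

Step 5
Reactants: 9 [(5S)-5-(3,4,5-trimethoxyphenyl)-4-(triisopropylsilyloxymethyl)-2,5-dihydrofuran-3-yl](3,4,5-trimethoxyphenyl)methanone
Product: 10 [(3R,4R,5R)-5-(3,4,5-trimethoxyphenyl)-4-(triisopropylsilyloxymethyl)oxolan-3-yl](3,4,5-trimethoxyphenyl)methanone (all-cis; 2R,3R,4R in the ring numbering used here)
Conditions: H2 (3 atm), 5 % Rh/Al2O3, EtOAc, rt
Reagents that add atoms: none
Why: Heterogeneous catalytic hydrogenation; syn delivery of two hydrogens to the ketone-conjugated C3=C4 bond from the face opposite the C2 aryl group sets C3 (R, silyloxymethyl cis to aryl) and C4 (R, aroyl also cis), and Rh on alumina is chosen because it has little tendency to cleave benzylic or allylic C–O bonds or to shift the double bond towards C2.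

Step 6
Reactants: 10 [(3R,4R,5R)-5-(3,4,5-trimethoxyphenyl)-4-(triisopropylsilyloxymethyl)oxolan-3-yl](3,4,5-trimethoxyphenyl)methanone
Product: 11 [(3S,4R,5R)-5-(3,4,5-trimethoxyphenyl)-4-(triisopropylsilyloxymethyl)oxolan-3-yl](3,4,5-trimethoxyphenyl)methanone (2,3-cis-3,4-trans; 2R,3R,4S in the ring numbering used here)
Conditions: DBU (0.3 equiv), CH2Cl2, rt
Reagents that add atoms: none
Why: Base-mediated epimerisation through the C4 enolate; C4–H is the only acidic C–H, so only this centre equilibrates and the crowded all-cis isomer should relax to the 3,4-trans isomer (C4 now S), while loss of O1 from the enolate is a reverse 5-endo-trig process with poor orbital overlap inside the ring and should be slow with a catalytic amine base at room temperature.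

Step 7
Reactants: 11 [(3S,4R,5R)-5-(3,4,5-trimethoxyphenyl)-4-(triisopropylsilyloxymethyl)oxolan-3-yl](3,4,5-trimethoxyphenyl)methanone
Product: 12 [(3S,4R,5R)-4-(hydroxymethyl)-5-(3,4,5-trimethoxyphenyl)oxolan-3-yl](3,4,5-trimethoxyphenyl)methanone (the target; 2R,3R,4S in the ring numbering used here)
Conditions: HF·pyridine, pyridine, THF, 0 °C to rt
Reagents that add atoms: none
Why: Fluoride-driven Si–O cleavage under buffered, non-basic conditions frees the primary alcohol without touching C4 or the beta-alkoxy ketone; in the 3,4-trans series the hydroxyl cannot reach the ketone, so 12 is expected as the open hydroxy ketone.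

## Compound list

1 | but-2-yne-1,4-diol | OCC#CCO | starting material
2 | 4-(triisopropylsilyloxy)but-2-yn-1-ol | OCC#CCO[Si](C(C)C)(C(C)C)C(C)C | intermediate
3 | (4-bromobut-2-ynyloxy)triisopropylsilane | BrCC#CCO[Si](C(C)C)(C(C)C)C(C)C | intermediate
4 | 3,4,5-trimethoxybenzaldehyde | COc1cc(C=O)cc(OC)c1OC | starting material
5 | trimethylsilyl ether of 6, (1S)-1-(3,4,5-trimethoxyphenyl)-2-(triisopropylsilyloxymethyl)-1-(trimethylsilyloxy)buta-2,3-diene | C=C=C(CO[Si](C(C)C)(C(C)C)C(C)C)[C@H](c1cc(OC)c(OC)c(OC)c1)O[Si](C)(C)C | intermediate
6 | (1S)-1-(3,4,5-trimethoxyphenyl)-2-(triisopropylsilyloxymethyl)buta-2,3-dien-1-ol | C=C=C(CO[Si](C(C)C)(C(C)C)C(C)C)[C@H](c1cc(OC)c(OC)c(OC)c1)O | intermediate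
7 | 5-iodo-1,2,3-trimethoxybenzene | COc1cc(I)cc(OC)c1OC | starting material
8 | carbon monoxide | [C-]#[O+] | starting material
9 | [(5S)-5-(3,4,5-trimethoxyphenyl)-4-(triisopropylsilyloxymethyl)-2,5-dihydrofuran-3-yl](3,4,5-trimethoxyphenyl)methanone | O=C(c1cc(OC)c(OC)c(OC)c1)C1=C(CO[Si](C(C)C)(C(C)C)C(C)C)[C@H](c2cc(OC)c(OC)c(OC)c2)OC1 | intermediate
10 | [(3R,4R,5R)-5-(3,4,5-trimethoxyphenyl)-4-(triisopropylsilyloxymethyl)oxolan-3-yl](3,4,5-trimethoxyphenyl)methanone, all-cis | COc1cc(C(=O)[C@H]2CO[C@@H](c3cc(OC)c(OC)c(OC)c3)[C@H]2CO[Si](C(C)C)(C(C)C)C(C)C)cc(OC)c1OC | intermediate
11 | [(3S,4R,5R)-5-(3,4,5-trimethoxyphenyl)-4-(triisopropylsilyloxymethyl)oxolan-3-yl](3,4,5-trimethoxyphenyl)methanone | COc1cc(C(=O)[C@@H]2CO[C@@H](c3cc(OC)c(OC)c(OC)c3)[C@H]2CO[Si](C(C)C)(C(C)C)C(C)C)cc(OC)c1OC | intermediate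
12 | [(3S,4R,5R)-4-(hydroxymethyl)-5-(3,4,5-trimethoxyphenyl)oxolan-3-yl](3,4,5-trimethoxyphenyl)methanone | COc1cc(C(=O)[C@@H]2CO[C@@H](c3cc(OC)c(OC)c(OC)c3)[C@H]2CO)cc(OC)c1OC | target

The aryl-bearing carbon is the same spatial centre throughout. Its label is S in 5, 6 and 9 and R in 10 to 12 only because C3 loses priority to the aryl group once it becomes sp3.

## Step count and least certain steps

Total step count: 7. Longest linear sequence: 7 steps (1 to 12); 4, 7 and 8 enter as commercial materials.

Key step (step 4, the proposed new method). Most likely to go wrong: ring closure at the substituted terminus C3 (three-membered ring instead of five), direct arylation of the allene before carbon monoxide has inserted, aroylation of the free hydroxyl, and base-promoted removal of the C2 proton of the product with loss of configuration or double-bond migration. These compete because aryl- and acylpalladium species add to allenes quickly and the closest known allenol couplings favour closure at the proximal carbon. Fallback, known chemistry, from 6 back to 9: iodocyclisation of 6 with N-iodosuccinimide in CH2Cl2 (5-endo halocyclisation of a 2,3-allenol, iodine on the central carbon) should give (2S)-4-iodo-2-(3,4,5-trimethoxyphenyl)-3-(triisopropylsilyloxymethyl)-2,5-dihydrofuran F1. Carbonylative Suzuki–Miyaura coupling of F1 with commercial 3,4,5-trimethoxyphenylboronic acid (PdCl2(PPh3)2, CO 1 atm, K2CO3, anisole, 80 °C) should then deliver 9.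

Step 3. Most likely to go wrong: bond formation at the CH2 terminus (homopropargyl carbinol), insufficient face selectivity with the electron-rich aldehyde, expulsion of the silyloxy group from the organochromium species (1,4-elimination), and reductive pinacol coupling of 4 by Mn/TMSCl. The oxygenated propargyl bromide is a less tested partner than alkyl- or silyl-substituted ones. Fallback from 3 and 4 back to 6: a Barbier allenylation with indium metal in THF/H2O, which tolerates oxygen next to the carbon–metal bond, should give racemic 1-(3,4,5-trimethoxyphenyl)-2-(triisopropylsilyloxymethyl)buta-2,3-dien-1-ol F2. Steglich esterification with (S)-2-methoxy-2-phenylacetic acid (EDC, DMAP, CH2Cl2, 0 °C) gives the (1S)-carbinol (2S)-2-methoxy-2-phenylacetate F3 and the (1R)-carbinol (2S)-2-methoxy-2-phenylacetate F4. These are separated by chromatography, and methanolysis of F3 (K2CO3, MeOH) returns 6. Half of the material is lost, but the same esters also serve to assign the configuration.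

Step 5. Most likely to go wrong: sluggish reduction of the tetrasubstituted alkene, over-reduction of the aryl ketone, hydrogenolysis of the benzylic and allylic C2–O1 bond, migration of the double bond to C2 (which would erase the stereocentre), or incomplete face selectivity. All of these are competing surface processes on a hindered substrate. Fallback from 9 back to 10: homogeneous conjugate hydride transfer with [(Ph3P)CuH]6 in wet toluene, which adds hydride to C3 anti to the aryl group and protonates the copper enolate. Any 11 formed in the protonation is carried along, since step 6 converges both C4 epimers. This fallback makes no new compound (F0).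

Step 6. Most likely to go wrong: beta-elimination of the ring oxygen from the C4 enolate (ring opening) or incomplete equilibration. Fallback from 10 to 12, bypassing 11: desilylation first (HF·pyridine) to the all-cis hydroxy ketone [(3R,4R,5R)-4-(hydroxymethyl)-5-(3,4,5-trimethoxyphenyl)oxolan-3-yl](3,4,5-trimethoxyphenyl)methanone F5. F5 is then equilibrated at C4 with catalytic K2CO3 in MeOH, a protic medium in which the enolate is reprotonated quickly and only the cis isomer can rest as a hemiketal, to give 12.

## Further compounds

F1 | step 4 | (2S)-4-iodo-2-(3,4,5-trimethoxyphenyl)-3-(triisopropylsilyloxymethyl)-2,5-dihydrofuran | IC1=C(CO[Si](C(C)C)(C(C)C)C(C)C)[C@H](c2cc(OC)c(OC)c(OC)c2)OC1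
F2 | step 3 | racemic 1-(3,4,5-trimethoxyphenyl)-2-(triisopropylsilyloxymethyl)buta-2,3-dien-1-ol | C=C=C(CO[Si](C(C)C)(C(C)C)C(C)C)C(O)c1cc(OC)c(OC)c(OC)c1
F3 | step 3 | (1S)-1-(3,4,5-trimethoxyphenyl)-2-(triisopropylsilyloxymethyl)buta-2,3-dien-1-yl (2S)-2-methoxy-2-phenylacetate | C=C=C(CO[Si](C(C)C)(C(C)C)C(C)C)[C@H](c1cc(OC)c(OC)c(OC)c1)OC(=O)[C@@H](OC)c1ccccc1
F4 | step 3 | (1R)-1-(3,4,5-trimethoxyphenyl)-2-(triisopropylsilyloxymethyl)buta-2,3-dien-1-yl (2S)-2-methoxy-2-phenylacetate | C=C=C(CO[Si](C(C)C)(C(C)C)C(C)C)[C@@H](c1cc(OC)c(OC)c(OC)c1)OC(=O)[C@@H](OC)c1ccccc1
F0 | step 5 | none | none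
F5 | step 6 | [(3R,4R,5R)-4-(hydroxymethyl)-5-(3,4,5-trimethoxyphenyl)oxolan-3-yl](3,4,5-trimethoxyphenyl)methanone, all-cis | COc1cc(C(=O)[C@H]2CO[C@@H](c3cc(OC)c(OC)c(OC)c3)[C@H]2CO)cc(OC)c1OC
A1 | alternative 1 | endo,exo-2,6-bis(3,4,5-trimethoxyphenyl)-3,7-dioxabicyclo[3.3.0]octan-8-one | O=C1O[C@H](c2cc(OC)c(OC)c(OC)c2)[C@H]2CO[C@@H](c3cc(OC)c(OC)c(OC)c3)[C@@H]12
A2 | alternative 1 | trans-3-diazo-4-[(3,4,5-trimethoxybenzyloxy)methyl]-5-(3,4,5-trimethoxyphenyl)oxolan-2-one | O=C1O[C@H](c2cc(OC)c(OC)c(OC)c2)[C@@H](COCc2cc(OC)c(OC)c(OC)c2)C1=[N+]=[N-]
A3 | alternative 2 | (2S)-3-methylene-4,4-bis(3,4,5-trimethoxybenzoyl)-2-(3,4,5-trimethoxyphenyl)tetrahydrofuran | C=C1[C@H](c2cc(OC)c(OC)c(OC)c2)OCC1(C(=O)c1cc(OC)c(OC)c(OC)c1)C(=O)c1cc(OC)c(OC)c(OC)c1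
A4 | alternative 2 | 2-{[(1R)-1-(3,4,5-trimethoxyphenyl)prop-2-ynyloxy]methyl}-1,3-bis(3,4,5-trimethoxyphenyl)propane-1,3-dione | C#C[C@H](c1cc(OC)c(OC)c(OC)c1)OCC(C(=O)c1cc(OC)c(OC)c(OC)c1)C(=O)c1cc(OC)c(OC)c(OC)c1
A5 | alternative 3 | dimethyl (2R,3R)-2-(3,4,5-trimethoxyphenyl)-3-(triisopropylsilyloxymethyl)tetrahydrofuran-4,4-dicarboxylate (ring numbering as used here) | COC(=O)C1(C(=O)OC)CO[C@@H](c2cc(OC)c(OC)c(OC)c2)[C@H]1CO[Si](C(C)C)(C(C)C)C(C)C
A6 | alternative 3 | dimethyl trans-2-(3,4,5-trimethoxyphenyl)-3-(triisopropylsilyloxymethyl)cyclopropane-1,1-dicarboxylate | COC(=O)C1(C(=O)OC)[C@H](c2cc(OC)c(OC)c(OC)c2)[C@H]1CO[Si](C(C)C)(C(C)C)C(C)C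
A7 | alternative 3 | formaldehyde | C=O
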